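Readings and results are simulated for an exercise, noise included.

The south-west run ended with 30.5% of its starting material left and the east run with 7.7%, so I set the leftover aside and looked at what each mM of catalyst had earned.

| setting | south-west | east | south-east | alpha | delta |
|---|---|---|---|---|---|
| starting material | 20 mM | 20 mM | 20 mM | 20 mM | 20 mM |
| second substrate | 20 mM | 20 mM | 46 mM | 20.0 mM | 60.0 mM |
| free catalyst | 0.33 mM | 1.3 mM | 1 mM | 1.0 mM | 0.25 mM |
| remark | run made earlier | run made earlier | run made earlier |  |  |
| time |  |  |  | 40 min | 40 min |

- south-west (time / min: target / %, starting material / %): 4.00: 2.1, 85.1; 8.00: 3.4, 73.8; 12.0: 4.4, 63.2; 15.0: 6.0, 55.8; 20.0: 7.4, 45.8; 25.0: 8.9, 38.1; 30.0: 9.6, 30.5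
- east (time / min: target / %, starting material / %): 1.50: 1.7, 87.3; 4.00: 6.2, 75.8; 8.00: 12.9, 61.7; 12.0: 17.4, 47.6; 15.0: 22.2, 38.4; 20.0: 27.6, 25.8; 30.0: 36.1, 7.7
- south-east (time / min: target / %, starting material / %): 2.50: 3.2, 84.5; 8.00: 9.1, 64.1; 12.0: 14.0, 52.7; 20.0: 21.9, 31.0; 30.0: 28.3, 14.5

(standard deviation of a reading: 0.5 percentage points)

- the numbers in the tables scatter with a standard deviation of 0.5 percentage points

* which one finishes higher in amount of target, in percent of the starting material charged ("neither" within 2 percentage points) (alpha / delta / neither)
* amount of target at the end, in percent of the starting material charged, alpha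
* amount of target at the end, in percent of the starting material charged, delta

I multiplied each target reading by the 1.0 mM of free catalyst in alpha and divided it by the free catalyst of its own run, all three runs having a starting-material charge of 20 mM. At 20.0 min, the south-west, east and south-east columns read 22.4%, 21.2% and 21.9%. Their mean, 21.9%, is the catalyst-scaled yield: target at that time per 1.0 mM of catalyst.

At 30.0 min the columns still lay together, at 29.1%, 27.8% and 28.3%. The south-east column, with 46 mM of second substrate, stayed beside the east column with 20 mM, so I dropped the second substrate from the reckoning. Earlier, the east column stood close to a line in time: at 12.0 min it read 13.4%, and the proportional share of the scaled yield is 13.1%.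

For 40 min I repeated the last south-east gain once, which gave 34.7% for alpha. Scaling by catalyst gave 8.68% for delta, so I expected alpha to finish higher than delta by more than the margin.

The forecast chose alpha, with 33% for alpha and 9% for delta, saying that delta “gains nothing from its excess second substrate”. My alpha figure stood higher than its value.

The flasks gave 32.5% for alpha and 8.81% for delta, so the higher one was alpha.

    target → over-reaction product (k = 3.30 × 10⁻⁴ s⁻¹)
    2 second substrate → homo dimer (k = 0.330 L mol⁻¹ s⁻¹)
    starting material → uncatalysed product (k = 5.20 × 10⁻⁴ s⁻¹)
    second substrate + free catalyst ⇌ catalyst intermediate B (K = 21.0 L mol⁻¹, k = 0.550 L mol⁻¹ s⁻¹)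
    starting material + free catalyst ⇌ catalyst intermediate A (K = 3600 L mol⁻¹, k = 27.0 L mol⁻¹ s⁻¹)
    catalyst intermediate B → free catalyst + second product (k = 0.0210 s⁻¹)
    catalyst intermediate A → free catalyst + target (k = 0.00450 s⁻¹)

In delta at 20.0 min, the scaled yield gave 5.46% and the flask held 5.38%, with 95.5% of its catalyst as catalyst intermediate A, the resting state. The neighbouring flask was delta read at 15 min. The same reckoning, with the catalyst ratio and the time ratio applied to the scaled yield, gave 4.10%. That flask held 4.23% of target, with 96.2% of its catalyst as catalyst intermediate A.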